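## Retrosynthetic overview

1. The pyran ring is closed last. The C4–C4a bond comes from a 6-endo hydroarylation of an aryl propargyl ether. The C2–O bond comes from an enantioconvergent copper-catalysed etherification of a tertiary propargylic carbonate with symmetric 4,6-dimethoxyresorcinol, itself made from resorcinol.
2. The carbonate comes from a methyl ketone and ethynyl Grignard. One double methylenation of a keto ester delivers both the methyl ketone and the exocyclic methylene.
3. Key step: the cyclohexanone comes from an α-quaternary cyclopentanone and diazoethane. CH(CH3) is inserted by a 1,2-shift of the ring CH2 (five to six ring expansion), which sets the tertiary methyl centre.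
4. The quaternary centre comes from 2-methylcyclopentanone and methyl acrylate by an auxiliary-controlled Michael addition.
5. Ring order: the carbocycle is bought five-membered and expanded to six, the arene is bought, and the pyran is formed last.

Assumption: the sense of induction of the chiral ligands in steps 2 and 7 must be found by experiment. In step 7 the enantiomer named is taken to give the drawn product; otherwise its mirror image is used.

## Route

Step 1
Reactants: 1 2-methylcyclopentanone (racemic); 2 methyl acrylate
Product: 5 methyl 3-[(1R)-1-methyl-2-oxocyclopentyl]propanoate, via ketimine 3 (not isolated), via adduct ketimine 4 (not isolated)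
Conditions: (S)-1-phenylethylamine (1.0 equiv), TsOH (cat.), toluene, Dean–Stark reflux; concentrate; 2 (1.3 equiv), THF, 40 °C, 48 h; then 20% aq AcOH, rt
Reagents that add atoms: water O; (S)-1-phenylethylamine C[C@H](N)c1ccccc1 (present only in 3 and 4, cleaved again)
Why: d'Angelo deracemising Michael addition: the ketimine reacts through its more substituted secondary enamine in a compact aza-ene-like transition state, and the phenyl group of the (S)-auxiliary shields one face, so the acrylate is attached to give the (R)-quaternary centre (about 90% ee, same sense as in the 2-methylcyclohexanone series).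

Step 2
Reactants: 5 methyl 3-[(1R)-1-methyl-2-oxocyclopentyl]propanoate; 6 N-ethyl-N-nitrosourea
Product: 8 methyl 3-[(1R,3R)-1,3-dimethyl-2-oxocyclohexyl]propanoate, via diazoethane 7 (not isolated)
Conditions: 6, 40% aq KOH/toluene, 0 °C, decant and dry over KOH pellets; add this solution of 7 (1.5 equiv) over 1 h to 5, Sc(OTf)3 (10 mol %), 2,6-bis(4-phenyl-4,5-dihydro-1,3-oxazol-2-yl)pyridine (12 mol %; the enantiomer that gives the (3R) product), 4 Å MS, toluene, −78 → −40 °C
Reagents that add atoms: none
Why: Proposed new method: catalyst-controlled Büchner–Curtius–Schlotterbeck (Tiffeneau–Demjanov-type) ring expansion of an α-quaternary cyclopentanone with diazoethane; the diazo carbon adds to the scandium-bound ketone, and in the β-oxido diazonium only the rotamer with the ring CH2 anti to N2 avoids a gauche clash between the diazo methyl and the quaternary carbon, so the CH2 (not the quaternary carbon) makes the 1,2-shift with inversion at the diazo carbon and loss of N2 to give the six-membered ketone; the pybox pocket chooses the prochiral face of diazoethane and so fixes C3 as R (methyls trans), the cold non-basic medium prevents epimerisation, the 2,2,6-trisubstituted product is too hindered for a second insertion, and the roughly 5% of ent-5 ends up as a separable cis-dimethyl diastereomer, which raises optical purity; the closest known reaction types are the Sc(OTf)3/chiral oxazoline-catalysed insertion of aryldiazomethanes into unsubstituted cycloalkanones and the achiral organoaluminium-promoted diazoethane homologation.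

Step 3
Reactants: 8 methyl 3-[(1R,3R)-1,3-dimethyl-2-oxocyclohexyl]propanoate
Product: 10 4-[(1R,3R)-1,3-dimethyl-2-methylidenecyclohexyl]butan-2-one, via methyl enol ether 9 (not isolated)
Conditions: Cp2Ti(μ-CH2)(μ-Cl)AlMe2 (3.0 equiv), pyridine (cat.), THF–toluene, −40 °C → rt; then 0.5 M HCl, THF, 0 °C, 30 min
Reagents that add atoms: Tebbe reagent Cp2Ti(μ-CH2)(μ-Cl)AlMe2 C[Al-]1(C)C[Ti](C2C=CC=C2)(C2C=CC=C2)[Cl+]1; water O
Why: Tebbe methylenation: the non-basic titanium methylidene converts the hindered, epimerisable ketone into the exocyclic alkene without touching C3 and turns the ester into its methyl enol ether, which cold dilute acid hydrolyses to the methyl ketone far faster than it can protonate the hindered 1,1-disubstituted alkene.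

Step 4
Reactants: 10 4-[(1R,3R)-1,3-dimethyl-2-methylidenecyclohexyl]butan-2-one; 11 ethynylmagnesium bromide
Product: 13 5-[(1R,3R)-1,3-dimethyl-2-methylidenecyclohexyl]-3-methylpent-1-yn-3-yl methyl carbonate (about 1:1 epimers at C3 of the pentynyl chain), via bromomagnesium alkoxide 12 (not isolated)
Conditions: 11 (1.5 equiv, 0.5 M in THF), THF, 0 °C → rt; then ClCO2Me (2.5 equiv), DMAP (cat.), 0 °C → rt
Reagents that add atoms: methyl chloroformate COC(=O)Cl
Why: Grignard 1,2-addition to an unhindered methyl ketone followed by in-flask O-acylation of the alkoxide; the new carbinol centre forms unselectively, which does not matter because it is erased and reset in step 7.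

Step 5
Reactants: 14 resorcinol
Product: 15 4,6-dibromobenzene-1,3-diol
Conditions: Br2 (2.05 equiv), CHCl3, 0 °C → rt; recrystallise
Reagents that add atoms: bromine BrBr
Why: Electrophilic aromatic bromination: both hydroxyls direct to C4 and C6, the flanked C2 is attacked last, and two equivalents stop at the 4,6-dibromide.

Step 6
Reactants: 15 4,6-dibromobenzene-1,3-diol
Product: 16 4,6-dimethoxybenzene-1,3-diol
Conditions: NaOMe (8 equiv, 5.4 M in MeOH), CuBr (20 mol %), DMF, 110 °C, N2, 12 h; then degassed 2 M HCl
Reagents that add atoms: sodium methoxide C[O-].[Na+]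
Why: Ullmann-type copper-catalysed methanolysis of ortho-bromophenolates: each bromine sits next to a copper-binding phenoxide, as in the established conversion of 3,5-dibromo-4-hydroxybenzaldehyde into syringaldehyde.

Step 7
Reactants: 13 5-[(1R,3R)-1,3-dimethyl-2-methylidenecyclohexyl]-3-methylpent-1-yn-3-yl methyl carbonate; 16 4,6-dimethoxybenzene-1,3-diol (3 equiv, excess recovered)
Product: 17 5-{[(3S)-5-[(1R,3R)-1,3-dimethyl-2-methylidenecyclohexyl]-3-methylpent-1-yn-3-yl]oxy}-2,4-dimethoxyphenol
Conditions: [Cu(MeCN)4]PF6 (5 mol %), 2,6-bis[(4S)-4-(3,5-di-tert-butylphenyl)-4,5-dihydro-1,3-oxazol-2-yl]pyridine (6 mol %), i-Pr2NEt (1.2 equiv), THF, −10 °C, N2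
Reagents that add atoms: none
Why: Proposed new method: enantioconvergent propargylic etherification of a dialkyl tertiary carbonate with a phenol; monovalent copper forms the acetylide of 13, and loss of methyl carbonate gives a planar copper allenylidene in which both epimers of 13 converge; the phenoxide of 16 then attacks the γ-carbon inside the confined pybox pocket on the face where the small methyl group rather than the CH2CH2R arm faces the aryl wall, giving the (S)-ether; the two hydroxyls of 16 are equivalent and its excess keeps the reaction at mono-alkylation; the closest known reaction types are the copper–pybox etherification of secondary propargylic esters with phenols, related copper–pybox aminations of ketone-derived carbonates, and the racemic CuCl2/DBU etherification of tertiary propargylic carbonates.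

Step 8
Reactants: 17 5-{[(3S)-5-[(1R,3R)-1,3-dimethyl-2-methylidenecyclohexyl]-3-methylpent-1-yn-3-yl]oxy}-2,4-dimethoxyphenol
Product: 18 metachromin B
Conditions: Ph3PAuNTf2 (3 mol %), CH2Cl2, 0 °C → rt
Reagents that add atoms: none
Why: Gold-catalysed 6-endo-dig intramolecular hydroarylation (Friedel–Crafts-type attack on the π-activated alkyne, then protodeauration): only one carbon ortho to the ether oxygen bears hydrogen and two ortho oxygens activate it, while the C–O bond at the stereocentre is never broken, so (S) is retained and the hindered exocyclic alkene is untouched.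

## Compound list

1 | 2-methylcyclopentanone (racemic) | CC1CCCC1=O | starting material
2 | methyl acrylate | C=CC(=O)OC | starting material
3 | 2-methyl-N-[(1S)-1-phenylethyl]cyclopentan-1-imine | CC1CCCC1=N[C@@H](C)c1ccccc1 | intermediate
4 | methyl 3-[(1R)-1-methyl-2-{[(1S)-1-phenylethyl]imino}cyclopentyl]propanoate | C[C@@H](c1ccccc1)N=C1CCC[C@]1(C)CCC(=O)OC | intermediate
5 | methyl 3-[(1R)-1-methyl-2-oxocyclopentyl]propanoate | O=C1CCC[C@]1(C)CCC(=O)OC | intermediate
6 | N-ethyl-N-nitrosourea | CCN(N=O)C(N)=O | starting material
7 | diazoethane | CC=[N+]=[N-] | intermediate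
8 | methyl 3-[(1R,3R)-1,3-dimethyl-2-oxocyclohexyl]propanoate | O=C1[C@H](C)CCC[C@]1(C)CCC(=O)OC | intermediate
9 | (1R,3R)-1-(3-methoxybut-3-en-1-yl)-1,3-dimethyl-2-methylidenecyclohexane | C=C1[C@H](C)CCC[C@]1(C)CCC(=C)OC | intermediate
10 | 4-[(1R,3R)-1,3-dimethyl-2-methylidenecyclohexyl]butan-2-one | C=C1[C@H](C)CCC[C@]1(C)CCC(C)=O | intermediate
11 | ethynylmagnesium bromide | C#C[Mg]Br | starting material
12 | bromomagnesium 5-[(1R,3R)-1,3-dimethyl-2-methylidenecyclohexyl]-3-methylpent-1-yn-3-olate (epimers at C3) | C=C1[C@H](C)CCC[C@]1(C)CCC(C)(C#C)O[Mg]Br | intermediate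
13 | 5-[(1R,3R)-1,3-dimethyl-2-methylidenecyclohexyl]-3-methylpent-1-yn-3-yl methyl carbonate (epimers at C3) | C=C1[C@H](C)CCC[C@]1(C)CCC(C)(C#C)OC(=O)OC | intermediate
14 | resorcinol | Oc1cccc(O)c1 | starting material
15 | 4,6-dibromobenzene-1,3-diol | Oc1cc(O)c(Br)cc1Br | intermediate
16 | 4,6-dimethoxybenzene-1,3-diol | COc1cc(OC)c(O)cc1O | intermediate
17 | 5-{[(3S)-5-[(1R,3R)-1,3-dimethyl-2-methylidenecyclohexyl]-3-methylpent-1-yn-3-yl]oxy}-2,4-dimethoxyphenol | C=C1[C@H](C)CCC[C@]1(C)CC[C@@](Oc1cc(O)c(OC)cc1OC)(C)C#C | intermediate
18 | metachromin B, (2S)-2-{2-[(1R,3R)-1,3-dimethyl-2-methylidenecyclohexyl]ethyl}-6,8-dimethoxy-2-methyl-2H-chromen-5-ol | C=C1[C@H](C)CCC[C@]1(C)CC[C@@]1(C)C=Cc2c(O)c(OC)cc(OC)c2O1 | target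

## Step count and risks

Total step count: 8.
Longest linear sequence: 6 (steps 1, 2, 3, 4, 7, 8).

The three steps most likely to fail are the following.

**Step 2 (proposed new step).** The risks are poor control of the C3 methyl centre, some migration of the quaternary carbon, and epoxide formation. The fallback uses known chemistry, sets out from 5 and comes back at 8.
- Me3SiCHN2 with BF3·OEt2 in CH2Cl2 at −78 °C inserts on the methylene side. This gives methyl 3-[(1R)-1-methyl-2-oxo-3-(trimethylsilyl)cyclohexyl]propanoate F1.
- Dilute HCl in THF removes silicon to give methyl 3-[(1R)-1-methyl-2-oxocyclohexyl]propanoate F2.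
- LiN(i-Pr)2 and then MeI at −78 °C methylate the only enolisable ring position. This gives 8 together with its epimer methyl 3-[(1R,3S)-1,3-dimethyl-2-oxocyclohexyl]propanoate F3.
- The two are separated on silica, and the unwanted epimer is re-equilibrated with DBU and recycled.

**Step 3.** The risks are that the ester reacts faster than the doubly flanked ketone, that conversion stays incomplete, or that the alkene migrates during the acid treatment. The fallback sets out from 8 and comes back at 10.
- The gem-dimetallic Lombardo–Takai reagent (Zn, CH2Br2, TiCl4, THF–CH2Cl2) methylenates only the ketone, without base. This gives methyl 3-[(1R,3R)-1,3-dimethyl-2-methylidenecyclohexyl]propanoate F4.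
- MeNHOMe·HCl with i-PrMgCl gives the Weinreb amide 3-[(1R,3R)-1,3-dimethyl-2-methylidenecyclohexyl]-N-methoxy-N-methylpropanamide F5.
- MeMgBr then gives 10, with no acid step.

**Step 7 (proposed new step).** The risks are weak discrimination of methyl against the primary alkyl arm, elimination to the enyne, and C-alkylation of the arene. The fallback uses known chemistry, sets out from 13 and 16 and comes back at 18.
- CuCl2 (cat.) and DBU in MeCN at 0 °C give the ether without selectivity. The product is 5-{[5-[(1R,3R)-1,3-dimethyl-2-methylidenecyclohexyl]-3-methylpent-1-yn-3-yl]oxy}-2,4-dimethoxyphenol as a 1:1 epimer mixture F6.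
- Ph3PAuNTf2 cyclises this mixture to 18 together with (2R)-2-{2-[(1R,3R)-1,3-dimethyl-2-methylidenecyclohexyl]ethyl}-6,8-dimethoxy-2-methyl-2H-chromen-5-ol F7.
- The two diastereomers are separated by preparative HPLC on a chiral stationary phase.

## Further compounds

F1 | step 2 | methyl 3-[(1R)-1-methyl-2-oxo-3-(trimethylsilyl)cyclohexyl]propanoate | O=C1C([Si](C)(C)C)CCC[C@]1(C)CCC(=O)OC
F2 | step 2 | methyl 3-[(1R)-1-methyl-2-oxocyclohexyl]propanoate | O=C1CCCC[C@]1(C)CCC(=O)OC
F3 | step 2 | methyl 3-[(1R,3S)-1,3-dimethyl-2-oxocyclohexyl]propanoate | O=C1[C@@H](C)CCC[C@]1(C)CCC(=O)OC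
F4 | step 3 | methyl 3-[(1R,3R)-1,3-dimethyl-2-methylidenecyclohexyl]propanoate | C=C1[C@H](C)CCC[C@]1(C)CCC(=O)OC
F5 | step 3 | 3-[(1R,3R)-1,3-dimethyl-2-methylidenecyclohexyl]-N-methoxy-N-methylpropanamide | C=C1[C@H](C)CCC[C@]1(C)CCC(=O)N(C)OC
F6 | step 7 | 5-{[5-[(1R,3R)-1,3-dimethyl-2-methylidenecyclohexyl]-3-methylpent-1-yn-3-yl]oxy}-2,4-dimethoxyphenol (1:1 epimers) | C=C1[C@H](C)CCC[C@]1(C)CCC(C)(C#C)Oc1cc(O)c(OC)cc1OC
F7 | step 7 | (2R)-2-{2-[(1R,3R)-1,3-dimethyl-2-methylidenecyclohexyl]ethyl}-6,8-dimethoxy-2-methyl-2H-chromen-5-ol | C=C1[C@H](C)CCC[C@]1(C)CC[C@]1(C)C=Cc2c(O)c(OC)cc(OC)c2O1
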